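The syringyl-bearing tetrahydrofuran ring (C1, O2, C3, C3a, C6a of the furo[3,4-c]furan) is made by photochemical Wolff ring contraction of a 3-diazotetrahydropyran-4-one. The step exploits the fact that C6a carries the one-carbon branch C6 and sits between C1 and C3a: the extruded ketone carbon becomes C6 as a ketene, which the benzylic hydroxyl on the C3a side chain captures at once, closing the second ring as a cis-fused lactone and fixing C6a. The precursor, a trans-2-aryl-5-(α-hydroxybenzyl) diazo ketone, comes from an asymmetric hetero-Diels–Alder reaction, a proline aldol addition and diazo transfer; lactone reduction, etherification and debenzylation complete the target.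

Key step: step 5

Remark: 4-(benzyloxy)-3,5-dimethoxybenzaldehyde is taken as a purchasable starting material, and the (R)-BINOL–titanium catalyst is assumed to add to the aldehyde Re face as with benzaldehyde (the antipodal ligand is used if the sense is reversed).

Step 1
Reactants: 1 4-(benzyloxy)-3,5-dimethoxybenzaldehyde; 2 (E)-1-methoxy-3-(trimethylsilyloxy)buta-1,3-diene
Product: 4 (R)-2-[4-(benzyloxy)-3,5-dimethoxyphenyl]-2,3-dihydro-4H-pyran-4-one, via silyl aldol adduct 3 (not isolated)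
Conditions: (R)-BINOL (20 mol%), Ti(OiPr)4 (10 mol%), 4 Å MS, Et2O, −20 °C; then CF3CO2H, CH2Cl2, 0 °C
Reagents that add atoms: none
Why: Catalytic asymmetric hetero-Diels–Alder reaction in its Mukaiyama aldol–cyclisation mode, in which the BINOL–titanium complex should direct the diene to the Re face of the aldehyde and so set C2 as (R), before acid closes the ring by oxa-Michael addition with loss of methanol.

Step 2
Reactants: 4 (R)-2-[4-(benzyloxy)-3,5-dimethoxyphenyl]-2,3-dihydro-4H-pyran-4-one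
Product: 5 (R)-2-[4-(benzyloxy)-3,5-dimethoxyphenyl]tetrahydro-4H-pyran-4-one
Conditions: L-Selectride (1.05 equiv), THF, −78 °C; aq. NH4Cl
Reagents that add atoms: none
Why: Conjugate (1,4) hydride reduction of the vinylogous ester by a hindered borohydride, which should leave the ketone, the benzyl ether and the C2 stereocentre untouched.

Step 3
Reactants: 5 (R)-2-[4-(benzyloxy)-3,5-dimethoxyphenyl]tetrahydro-4H-pyran-4-one; 6 3,4,5-trimethoxybenzaldehyde
Product: 7 (2R,5S)-2-[4-(benzyloxy)-3,5-dimethoxyphenyl]-5-[(R)-hydroxy(3,4,5-trimethoxyphenyl)methyl]tetrahydro-4H-pyran-4-one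
Conditions: L-proline (30 mol%), 6 (3 equiv), DMSO, H2O (2 equiv), rt
Reagents that add atoms: none
Why: Proline-catalysed direct aldol addition through the hydrogen-bonded enamine transition state: the enamine should form on the less hindered C5 side and L-proline should set C5 as (S) and the carbinol as (R) (anti), which with (R)-C2 is the diequatorial 2,5-trans isomer, reagent control being expected to outweigh the weak bias of the remote aryl group.

Step 4
Reactants: 7 (2R,5S)-2-[4-(benzyloxy)-3,5-dimethoxyphenyl]-5-[(R)-hydroxy(3,4,5-trimethoxyphenyl)methyl]tetrahydro-4H-pyran-4-one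
Product: 9 (2S,5S)-2-[4-(benzyloxy)-3,5-dimethoxyphenyl]-3-diazo-5-[(R)-hydroxy(3,4,5-trimethoxyphenyl)methyl]tetrahydro-4H-pyran-4-one, via trifluoroacetyl ketone 8 (not isolated)
Conditions: LiHMDS (2.2 equiv), THF, −78 °C; CF3CO2CH2CF3, −78 °C; aq. HCl; then MsN3, Et3N, H2O (1 equiv), MeCN, rt; aq. K2CO3/MeOH wash
Reagents that add atoms: methanesulfonyl azide, CS(=O)(=O)N=[N+]=[N-]
Why: Deacylative (detrifluoroacetylative) Regitz-type diazo transfer: the lithium aldolate should steer the second deprotonation to the unsubstituted α′-methylene C3, C-trifluoroacetylation activates that carbon, and the sulfonyl azide replaces the acyl group by N2 without touching a stereocentre (the C2 descriptor changes only by priority), any O-trifluoroacetate being cleaved in the basic wash.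

Step 5
Reactants: 9 (2S,5S)-2-[4-(benzyloxy)-3,5-dimethoxyphenyl]-3-diazo-5-[(R)-hydroxy(3,4,5-trimethoxyphenyl)methyl]tetrahydro-4H-pyran-4-one
Product: 11 (3R,3aS,6R,6aR)-6-[4-(benzyloxy)-3,5-dimethoxyphenyl]-3-(3,4,5-trimethoxyphenyl)tetrahydro-1H,3H-furo[3,4-c]furan-1-one, via hydroxy ketene 10 (not isolated)
Conditions: hν (365 nm LED), THF (0.01 M, degassed), 0 °C → rt
Reagents that add atoms: none
Why: Excitation of the s-Z-locked cyclic α-diazo ketone should expel N2 with concerted 1,2-shift of C5 from the carbonyl carbon to the diazo carbon (photo-Wolff rearrangement), contracting the six-membered ring to the tetrahydrofuran and turning the former C4 into an exocyclic ketene carbon. The closest known reaction type is the Wolff ring contraction of cyclic 2-diazo ketones with capture of the ketene by an alcohol. The tetrahydrofuran arises by this 1,2-shift and not by a cyclisation, while the lactone ring closes by 5-exo-dig addition of the benzylic hydroxyl to the ketene carbonyl carbon. C5 migrates with retention and C2 and the carbinol carbon are not touched, so the trans relation of aryl group and side chain is carried into the five-membered ring; the new stereocentre C6a is set on ketonisation of the lactone enol, because only the cis-fused 5/5 lactone can form. The step needs rearrangement to outrun 1,2-hydrogen shift from C2 and O–H insertion, which the concerted pathway of the s-Z diazo ketone under metal-free irradiation should secure, and intramolecular ketene capture to outrun dimerisation, which high dilution in a non-nucleophilic solvent should secure.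

Step 6
Reactants: 11 (3R,3aS,6R,6aR)-6-[4-(benzyloxy)-3,5-dimethoxyphenyl]-3-(3,4,5-trimethoxyphenyl)tetrahydro-1H,3H-furo[3,4-c]furan-1-one
Product: 12 {(2R,3S,4S)-2-[4-(benzyloxy)-3,5-dimethoxyphenyl]-4-[(R)-hydroxy(3,4,5-trimethoxyphenyl)methyl]oxolan-3-yl}methanol
Conditions: LiAlH4, THF, 0 °C; H2O, aq. NaOH work-up
Reagents that add atoms: none
Why: Hydride reduction of the lactone to the 1,4-diol, which should be fast enough to avoid epimerisation α to the carbonyl and leaves the ethers and all four stereocentres as they are.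

Step 7
Reactants: 12 {(2R,3S,4S)-2-[4-(benzyloxy)-3,5-dimethoxyphenyl]-4-[(R)-hydroxy(3,4,5-trimethoxyphenyl)methyl]oxolan-3-yl}methanol
Product: 14 (1R,3aS,4R,6aS)-1-[4-(benzyloxy)-3,5-dimethoxyphenyl]-4-(3,4,5-trimethoxyphenyl)tetrahydro-1H,3H-furo[3,4-c]furan, via primary mesylate 13 (not isolated)
Conditions: MsCl (1.1 equiv), pyridine, 0 °C → rt
Reagents that add atoms: none
Why: Selective sulfonylation of the primary alcohol followed by intramolecular Williamson etherification (5-exo-tet) by the secondary benzylic hydroxyl, in which the benzylic C–O bond is not broken, so C4 keeps its configuration and the aryl group stays exo.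

Step 8
Reactants: 14 (1R,3aS,4R,6aS)-1-[4-(benzyloxy)-3,5-dimethoxyphenyl]-4-(3,4,5-trimethoxyphenyl)tetrahydro-1H,3H-furo[3,4-c]furan
Product: 15 4-[(1R,3aS,4R,6aS)-4-(3,4,5-trimethoxyphenyl)tetrahydro-1H,3H-furo[3,4-c]furan-1-yl]-2,6-dimethoxyphenol
Conditions: H2 (1 atm), 10% Pd/C, EtOAc, rt
Reagents that add atoms: none
Why: Catalytic hydrogenolysis of the aryl benzyl ether, which under neutral conditions at 1 atm should be faster than cleavage of the cyclic dibenzylic ether bonds and touches no stereocentre.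

Compound list
1 | 4-(benzyloxy)-3,5-dimethoxybenzaldehyde | COc1cc(C=O)cc(OC)c1OCc1ccccc1 | starting material
2 | (E)-1-methoxy-3-(trimethylsilyloxy)buta-1,3-diene | CO/C=C/C(=C)O[Si](C)(C)C | starting material
3 | (R,E)-5-[4-(benzyloxy)-3,5-dimethoxyphenyl]-1-methoxy-5-(trimethylsilyloxy)pent-1-en-3-one | CO/C=C/C(=O)C[C@@H](O[Si](C)(C)C)c1cc(OC)c(OCc2ccccc2)c(OC)c1 | intermediate
4 | (R)-2-[4-(benzyloxy)-3,5-dimethoxyphenyl]-2,3-dihydro-4H-pyran-4-one | O=C1C[C@H](c2cc(OC)c(OCc3ccccc3)c(OC)c2)OC=C1 | intermediate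
5 | (R)-2-[4-(benzyloxy)-3,5-dimethoxyphenyl]tetrahydro-4H-pyran-4-one | O=C1C[C@H](c2cc(OC)c(OCc3ccccc3)c(OC)c2)OCC1 | intermediate
6 | 3,4,5-trimethoxybenzaldehyde | COc1cc(C=O)cc(OC)c1OC | starting material
7 | (2R,5S)-2-[4-(benzyloxy)-3,5-dimethoxyphenyl]-5-[(R)-hydroxy(3,4,5-trimethoxyphenyl)methyl]tetrahydro-4H-pyran-4-one | O=C1C[C@H](c2cc(OC)c(OCc3ccccc3)c(OC)c2)OC[C@H]1[C@@H](O)c1cc(OC)c(OC)c(OC)c1 | intermediate
8 | (2R,5S)-2-[4-(benzyloxy)-3,5-dimethoxyphenyl]-5-[(R)-hydroxy(3,4,5-trimethoxyphenyl)methyl]-3-(trifluoroacetyl)tetrahydro-4H-pyran-4-one (C3 epimers and enol) | O=C1C(C(=O)C(F)(F)F)[C@H](c2cc(OC)c(OCc3ccccc3)c(OC)c2)OC[C@H]1[C@@H](O)c1cc(OC)c(OC)c(OC)c1 | intermediate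
9 | (2S,5S)-2-[4-(benzyloxy)-3,5-dimethoxyphenyl]-3-diazo-5-[(R)-hydroxy(3,4,5-trimethoxyphenyl)methyl]tetrahydro-4H-pyran-4-one | O=C1C(=[N+]=[N-])[C@H](c2cc(OC)c(OCc3ccccc3)c(OC)c2)OC[C@H]1[C@@H](O)c1cc(OC)c(OC)c(OC)c1 | intermediate
10 | {(2S,4S)-2-[4-(benzyloxy)-3,5-dimethoxyphenyl]-4-[(R)-hydroxy(3,4,5-trimethoxyphenyl)methyl]oxolan-3-ylidene}methanone (ketene) | O=C=C1[C@H](c2cc(OC)c(OCc3ccccc3)c(OC)c2)OC[C@H]1[C@@H](O)c1cc(OC)c(OC)c(OC)c1 | intermediate
11 | (3R,3aS,6R,6aR)-6-[4-(benzyloxy)-3,5-dimethoxyphenyl]-3-(3,4,5-trimethoxyphenyl)tetrahydro-1H,3H-furo[3,4-c]furan-1-one | O=C1O[C@@H](c2cc(OC)c(OC)c(OC)c2)[C@@H]2CO[C@@H](c3cc(OC)c(OCc4ccccc4)c(OC)c3)[C@H]12 | intermediate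
12 | {(2R,3S,4S)-2-[4-(benzyloxy)-3,5-dimethoxyphenyl]-4-[(R)-hydroxy(3,4,5-trimethoxyphenyl)methyl]oxolan-3-yl}methanol | OC[C@H]1[C@H](c2cc(OC)c(OCc3ccccc3)c(OC)c2)OC[C@H]1[C@@H](O)c1cc(OC)c(OC)c(OC)c1 | intermediate
13 | {(2R,3S,4S)-2-[4-(benzyloxy)-3,5-dimethoxyphenyl]-4-[(R)-hydroxy(3,4,5-trimethoxyphenyl)methyl]oxolan-3-yl}methyl methanesulfonate | CS(=O)(=O)OC[C@H]1[C@H](c2cc(OC)c(OCc3ccccc3)c(OC)c2)OC[C@H]1[C@@H](O)c1cc(OC)c(OC)c(OC)c1 | intermediate
14 | (1R,3aS,4R,6aS)-1-[4-(benzyloxy)-3,5-dimethoxyphenyl]-4-(3,4,5-trimethoxyphenyl)tetrahydro-1H,3H-furo[3,4-c]furan | COc1cc([C@@H]2OC[C@@H]3[C@H]2CO[C@H]3c2cc(OC)c(OC)c(OC)c2)cc(OC)c1OCc1ccccc1 | intermediate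
15 | 4-[(1R,3aS,4R,6aS)-4-(3,4,5-trimethoxyphenyl)tetrahydro-1H,3H-furo[3,4-c]furan-1-yl]-2,6-dimethoxyphenol | COc1cc([C@@H]2OC[C@@H]3[C@H]2CO[C@H]3c2cc(OC)c(OC)c(OC)c2)cc(OC)c1O | target

Total step count: 8. Longest linear sequence: 8 steps (from 1).

Steps most likely to fail

Step 3. Enamine formation may be slow with the ketone as limiting reagent, some enamine may form toward C3, and the catalyst-preferred face at C5 is the conformationally less favoured one for the (R)-ketone, so facial selectivity may erode. The fallback sets out from 4 and comes back at 7, and makes the C5–carbinol bond while C5 is still sp2. Compound 4 is iodinated at C5 (I2, pyridine, CH2Cl2) to give (R)-2-[4-(benzyloxy)-3,5-dimethoxyphenyl]-5-iodo-2,3-dihydro-4H-pyran-4-one F1. Palladium-catalysed formylation (Pd(PPh3)4, CO, Bu3SnH) gives (R)-2-[4-(benzyloxy)-3,5-dimethoxyphenyl]-4-oxo-3,4-dihydro-2H-pyran-5-carbaldehyde F2. Catalytic enantioselective aryl transfer from (3,4,5-trimethoxyphenyl)boronic acid and Et2Zn with a chiral amino alcohol ligand should set the carbinol centre under reagent control and give (R)-2-[4-(benzyloxy)-3,5-dimethoxyphenyl]-5-[(S)-hydroxy(3,4,5-trimethoxyphenyl)methyl]-2,3-dihydro-4H-pyran-4-one F3. L-Selectride 1,4-reduction with protonation of the enolate should then place the side chain equatorial, trans to the C2 aryl group, and return 7.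

Step 5. 1,2-Hydrogen shift from C2 or O–H insertion may compete with the rearrangement, or the ketene may react between molecules before the hydroxyl reaches it. The fallback sets out from 9 and comes back at 11. Irradiation in methanol should trap the ketene with solvent as methyl (2R,4S)-2-[4-(benzyloxy)-3,5-dimethoxyphenyl]-4-[(R)-hydroxy(3,4,5-trimethoxyphenyl)methyl]oxolane-3-carboxylate F4 (both C3 epimers). DBU in warm toluene should then equilibrate C3 and close the cis-fused lactone 11 with loss of methanol.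

Step 4. The free hydroxyl may be acylated, the dianion may undergo retro-aldol cleavage, or enolisation may occur at C5. The fallback sets out from 7 and comes back at 9, and takes the hydroxyl out of play. Silylation (TESCl, imidazole) gives (2R,5S)-2-[4-(benzyloxy)-3,5-dimethoxyphenyl]-5-[(R)-(triethylsilyloxy)(3,4,5-trimethoxyphenyl)methyl]tetrahydro-4H-pyran-4-one F5. Enolisation with one equivalent of LiHMDS and trifluoroacetylation gives the 3-(trifluoroacetyl) ketone F6, and mesyl azide/Et3N gives (2S,5S)-2-[4-(benzyloxy)-3,5-dimethoxyphenyl]-3-diazo-5-[(R)-(triethylsilyloxy)(3,4,5-trimethoxyphenyl)methyl]tetrahydro-4H-pyran-4-one F7. HF·pyridine removes the silyl group and returns 9.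

Further compounds
F1 | step 3 | (R)-2-[4-(benzyloxy)-3,5-dimethoxyphenyl]-5-iodo-2,3-dihydro-4H-pyran-4-one | O=C1C[C@H](c2cc(OC)c(OCc3ccccc3)c(OC)c2)OC=C1I
F2 | step 3 | (R)-2-[4-(benzyloxy)-3,5-dimethoxyphenyl]-4-oxo-3,4-dihydro-2H-pyran-5-carbaldehyde | O=C1C[C@H](c2cc(OC)c(OCc3ccccc3)c(OC)c2)OC=C1C=O
F3 | step 3 | (R)-2-[4-(benzyloxy)-3,5-dimethoxyphenyl]-5-[(S)-hydroxy(3,4,5-trimethoxyphenyl)methyl]-2,3-dihydro-4H-pyran-4-one | O=C1C[C@H](c2cc(OC)c(OCc3ccccc3)c(OC)c2)OC=C1[C@@H](O)c1cc(OC)c(OC)c(OC)c1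
F4 | step 5 | methyl (2R,4S)-2-[4-(benzyloxy)-3,5-dimethoxyphenyl]-4-[(R)-hydroxy(3,4,5-trimethoxyphenyl)methyl]oxolane-3-carboxylate (C3 epimers) | COC(=O)C1[C@H](c2cc(OC)c(OCc3ccccc3)c(OC)c2)OC[C@H]1[C@@H](O)c1cc(OC)c(OC)c(OC)c1
F5 | step 4 | (2R,5S)-2-[4-(benzyloxy)-3,5-dimethoxyphenyl]-5-[(R)-(triethylsilyloxy)(3,4,5-trimethoxyphenyl)methyl]tetrahydro-4H-pyran-4-one | O=C1C[C@H](c2cc(OC)c(OCc3ccccc3)c(OC)c2)OC[C@H]1[C@@H](O[Si](CC)(CC)CC)c1cc(OC)c(OC)c(OC)c1
F6 | step 4 | (2R,5S)-2-[4-(benzyloxy)-3,5-dimethoxyphenyl]-5-[(R)-(triethylsilyloxy)(3,4,5-trimethoxyphenyl)methyl]-3-(trifluoroacetyl)tetrahydro-4H-pyran-4-one (C3 epimers and enol) | O=C1C(C(=O)C(F)(F)F)[C@H](c2cc(OC)c(OCc3ccccc3)c(OC)c2)OC[C@H]1[C@@H](O[Si](CC)(CC)CC)c1cc(OC)c(OC)c(OC)c1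
F7 | step 4 | (2S,5S)-2-[4-(benzyloxy)-3,5-dimethoxyphenyl]-3-diazo-5-[(R)-(triethylsilyloxy)(3,4,5-trimethoxyphenyl)methyl]tetrahydro-4H-pyran-4-one | O=C1C(=[N+]=[N-])[C@H](c2cc(OC)c(OCc3ccccc3)c(OC)c2)OC[C@H]1[C@@H](O[Si](CC)(CC)CC)c1cc(OC)c(OC)c(OC)c1
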